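    starting material + free catalyst ⇌ catalyst intermediate A (K1 = 0.186 L mol⁻¹, k1 = 0.596 L mol⁻¹ s⁻¹)
    catalyst intermediate A → catalyst intermediate B (k2 = 0.596 s⁻¹)
    catalyst intermediate B → free catalyst + target (k3 = 1.72 s⁻¹)
    free catalyst + target → free catalyst + over-reaction product (k4 = 0.0437 L mol⁻¹ s⁻¹)

| flask | starting material | free catalyst | time |
|---|---|---|---|
| Sunday's | 2.1 M | 40 mM | 80 s |
| Monday's | 2.1 M | 60 mM | 80 s |
| Friday's | 2.1 M | 100 mM | 80 s |

- "hardly changes" means that all values lie within two and a half points (for a concentration: within two and a half percent of the largest)
- run time (Sunday's): 80 s

* share of target in all that became target or over-reaction product for Sunday's, Monday's, Friday's, in this order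
* the shape of the row from first to last (falls, then rises / falls all the way / hardly changes / rises all the way / rises, then falls)

I start with the easy step: catalyst intermediate A lives 0.263 s, far shorter than the run of 80 s, so I set its making equal to its loss by falling back and going on. Target then appears at T × starting material × free catalyst, with

T = forward constant × onward constant / (fall-back constant + onward constant) = 0.0935 L mol⁻¹ s⁻¹

Over-reaction goes at its constant × target × free catalyst, so free catalyst cancels from the quotient of the two rates. I carry one quantity, s = 0.468: the over-reaction constant over T, a selectivity factor. With x the part of the charge not yet target or over-reaction product, the quotient integrates to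

target = (x^s − x) / (1 − s), share = target / (1 − x)

Here a smaller x gives a smaller share, so I bracket x. The free part of the catalyst is f = 1 / (1 + B × starting material), where B = 0.211 L mol⁻¹ counts both intermediates, and at steady f, x = exp(−T × f × catalyst × time). With the full 2.1 M put into this formula, f comes to 0.693, and it rises as starting material falls, which gives the upper bound on x within this reckoning. Setting f to 1 gives a first lower bound; the starting material left there caps f, and that cap gives my tighter lower bound.

Sunday's: x from 0.798 to 0.813, share from 94.7 % to 95.1 %

Monday's: x from 0.705 to 0.733, share from 91.8 % to 92.7 %

Friday's: x from 0.539 to 0.596, share from 85.6 % to 87.9 %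

The brackets do not touch: Sunday's lower end stands above Monday's upper end, and Monday's lower end above Friday's upper end, so by hand the row falls.

The forecast says 95 %, 92.5 %, 87.1 %, falls all the way, on the ground that “selectivity depends essentially on how far conversion has gone”. Each of its values stands between the two ends of my range for that flask, though I commit to ranges, not points.

The simulation gives 95.0 %, 92.4 %, 87.1 %, falls all the way.

In Sunday's flask at 37.6 s, catalyst intermediate A has a half-life of 1.2 s by the onward step, against 41 s for starting material by the forward rate alone, and at 80.0 s the rate at which it is made over the rate at which it is used up, each step taken net, is 0.997. Taking x as the starting material left at 800 s, s turns Sunday's 7.62 % into 42.0 % target where that flask holds 42.0 %, and Monday's 1.78 % into 25.2 % where that flask holds 25.1 %.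

The numbers were chosen freely; the run is a simulation.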